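**Retrosynthetic overview** (ring A numbered as in the target: C1–OH, C2–OAr, C3/C4/C5–Br, C6–H; ring B: C1'–O, C3'/C5'–Br, C6'–OH)
1. Feature: the C3–C4–C5 bromine triad of ring A is symmetric about C4, and C4 is para to the C1 hydroxyl. C4 is therefore carried as NH2 (it directs Br to C3 and C5, then becomes Br), and C1 as NO2 (it activates C2 for ether formation, then becomes OH).
2. Endgame disconnections: ring-B O–Me (last), C1–OH from C1–NH2 from C1–NO2, and C4–Br from C4–NH2.
3. Key disconnection: C3–Br and C5–Br, made by amino-directed dibromination of 3-(3,5-dibromo-2-methoxyphenoxy)-4-nitroaniline.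
4. C2–O ether bond by SNAr of 3,5-dibromo-2-methoxyphenol on 3-fluoro-4-nitroaniline; the phenol comes from 3,5-dibromosalicylaldehyde by O-methylation and Baeyer–Villiger oxidation.
5. No ring is formed: both benzene rings are bought and only decorated.

Key step: step 4

Remark: the target has no stereocentre and its diaryl ether axis is not configurationally stable, so it is prepared as the single achiral compound.

**Step 1**
Reactants: 1 3,5-dibromosalicylaldehyde (3,5-dibromo-2-hydroxybenzaldehyde)
Product: 2 3,5-dibromo-2-methoxybenzaldehyde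
Conditions: MeI, K2CO3, DMF, rt → 40 °C
Reagents that add atoms: iodomethane CI
Why: Williamson O-alkylation: carbonate deprotonates the acidic, chelated phenol and the phenoxide is methylated by iodomethane, the aldehyde and aryl bromides being inert.

**Step 2**
Reactants: 2 3,5-dibromo-2-methoxybenzaldehyde
Product: 4 3,5-dibromo-2-methoxyphenol, via aryl formate 3 (not isolated)
Conditions: mCPBA, CH2Cl2, 40 °C; then MeOH, cat. HCl, rt
Reagents that add atoms: 3-chloroperbenzoic acid OOC(=O)c1cccc(Cl)c1
Why: Baeyer–Villiger (Dakin-type) oxidation: in the Criegee adduct the ortho-methoxy aryl group should migrate to oxygen to give formate 3, which acid-catalysed methanolysis cleaves to the phenol without touching the methyl ether.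

**Step 3**
Reactants: 4 3,5-dibromo-2-methoxyphenol; 5 3-fluoro-4-nitroaniline
Product: 6 3-(3,5-dibromo-2-methoxyphenoxy)-4-nitroaniline
Conditions: K2CO3, DMSO, 110 °C
Reagents that add atoms: none
Why: Nucleophilic aromatic substitution (addition–elimination): the phenoxide of 4 displaces the fluoride ortho to the nitro group through a nitro-stabilised Meisenheimer adduct, the amino group being meta to the reacting carbon and too weakly nucleophilic to compete.

**Step 4**
Reactants: 6 3-(3,5-dibromo-2-methoxyphenoxy)-4-nitroaniline; 7 bromine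
Product: 9 2,6-dibromo-3-(3,5-dibromo-2-methoxyphenoxy)-4-nitroaniline, via monobromide 8 (not isolated)
Conditions: Br2 (2.3 equiv), AcOH, rt → 50 °C
Reagents that add atoms: bromine BrBr (compound 7)
Why: Electrophilic aromatic substitution: bromine attacks the carbons ortho to the amino group through nitrogen-stabilised Wheland intermediates, first at the open C5 (also para to the ether oxygen) to give monobromide 8 and then at C3 between the amino and aryloxy groups, so the C5–Br and C3–Br bonds of ring A are made in one flask. The closest known reaction type is the ortho,ortho-dibromination of 4-nitroaniline with bromine in acetic acid. No ring is closed and no stereocentre is created. The step needs ring A to react at C3 and C5 and not at C6 or on ring B: C6 is meta to the amino group and ortho to nitro, while the two free carbons of ring B are meta to its methoxy group, flanked by bromine and on a ring already deactivated by two halogens. The para-nitro group lowers the reactivity of the aniline enough that substitution should end at the dibromide and the amine should not be oxidised.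

**Step 5**
Reactants: 9 2,6-dibromo-3-(3,5-dibromo-2-methoxyphenoxy)-4-nitroaniline
Product: 11 1,2,3-tribromo-4-(3,5-dibromo-2-methoxyphenoxy)-5-nitrobenzene, via diazonium bromide 10 (not isolated)
Conditions: t-BuONO, CuBr2, MeCN, 0 → 60 °C
Reagents that add atoms: copper(II) bromide Br[Cu]Br; tert-butyl nitrite CC(C)(C)ON=O (its nitrogen stays only in intermediate 10)
Why: Sandmeyer bromo-dediazoniation under aprotic conditions: the alkyl nitrite diazotises the weakly basic, doubly ortho-brominated amine and the aryl radical formed by copper electron transfer takes bromine from CuBr2, as is known for 2,6-dibromo-4-nitroanilines, the ether oxygen being meta to the diazonium group so that no cyclisation is open.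

**Step 6**
Reactants: 11 1,2,3-tribromo-4-(3,5-dibromo-2-methoxyphenoxy)-5-nitrobenzene
Product: 12 3,4,5-tribromo-2-(3,5-dibromo-2-methoxyphenoxy)aniline
Conditions: Fe powder, AcOH, EtOH, 70 °C
Reagents that add atoms: none
Why: Béchamp-type dissolving-metal reduction: iron in acetic acid should take the nitro group through the nitroso and hydroxylamine stages to the amine without cleaving aryl C–Br bonds or the diaryl ether.

**Step 7**
Reactants: 12 3,4,5-tribromo-2-(3,5-dibromo-2-methoxyphenoxy)aniline
Product: 14 3,4,5-tribromo-2-(3,5-dibromo-2-methoxyphenoxy)phenol, via diazonium hydrogensulfate 13 (not isolated)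
Conditions: NaNO2, conc. H2SO4, AcOH, 0–10 °C; then aq. Cu(NO3)2 (large excess), Cu2O (initiator), rt
Reagents that add atoms: water O; sodium nitrite [Na+].[O-]N=O and sulfuric acid OS(=O)(=O)O (their atoms stay only in intermediate 13)
Why: Diazotisation with nitrosylsulfuric acid followed by copper(I)-initiated, copper(II)-mediated hydroxy-dediazoniation: at room temperature the aryl radical should be captured by aquated Cu(II) faster than it can add to ring B, and no aryl cation arises that the neighbouring methoxy oxygen could trap.

**Step 8**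
Reactants: 14 3,4,5-tribromo-2-(3,5-dibromo-2-methoxyphenoxy)phenol
Product: 16 3,4,5-tribromo-2-(3,5-dibromo-2-hydroxyphenoxy)phenol (target), via bis(dibromoboryl) ether 15 (not isolated)
Conditions: BBr3 (3 equiv), CH2Cl2, −78 °C → rt; then H2O
Reagents that add atoms: boron tribromide BrB(Br)Br (its atoms stay only in intermediate 15)
Why: Lewis-acid ether cleavage: BBr3 coordinates the methoxy oxygen and bromide removes the methyl group by SN2 while the free phenol is held as its borate, the diaryl ether having no sp3 carbon to attack, and aqueous work-up should release both phenols.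

**Compound list**
1 | 3,5-dibromosalicylaldehyde | O=Cc1cc(Br)cc(Br)c1O | starting material
2 | 3,5-dibromo-2-methoxybenzaldehyde | COc1c(Br)cc(Br)cc1C=O | intermediate
3 | 3,5-dibromo-2-methoxyphenyl formate | COc1c(Br)cc(Br)cc1OC=O | intermediate
4 | 3,5-dibromo-2-methoxyphenol | COc1c(Br)cc(Br)cc1O | intermediate
5 | 3-fluoro-4-nitroaniline | Nc1ccc([N+](=O)[O-])c(F)c1 | starting material
6 | 3-(3,5-dibromo-2-methoxyphenoxy)-4-nitroaniline | Nc1ccc([N+](=O)[O-])c(Oc2cc(Br)cc(Br)c2OC)c1 | intermediate
7 | bromine | BrBr | starting material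
8 | 2-bromo-5-(3,5-dibromo-2-methoxyphenoxy)-4-nitroaniline | Nc1cc(Oc2cc(Br)cc(Br)c2OC)c([N+](=O)[O-])cc1Br | intermediate
9 | 2,6-dibromo-3-(3,5-dibromo-2-methoxyphenoxy)-4-nitroaniline | Nc1c(Br)cc([N+](=O)[O-])c(Oc2cc(Br)cc(Br)c2OC)c1Br | intermediate
10 | 2,6-dibromo-3-(3,5-dibromo-2-methoxyphenoxy)-4-nitrobenzenediazonium bromide | N#[N+]c1c(Br)cc([N+](=O)[O-])c(Oc2cc(Br)cc(Br)c2OC)c1Br.[Br-] | intermediate
11 | 1,2,3-tribromo-4-(3,5-dibromo-2-methoxyphenoxy)-5-nitrobenzene | O=[N+]([O-])c1cc(Br)c(Br)c(Br)c1Oc1cc(Br)cc(Br)c1OC | intermediate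
12 | 3,4,5-tribromo-2-(3,5-dibromo-2-methoxyphenoxy)aniline | Nc1cc(Br)c(Br)c(Br)c1Oc1cc(Br)cc(Br)c1OC | intermediate
13 | 3,4,5-tribromo-2-(3,5-dibromo-2-methoxyphenoxy)benzenediazonium hydrogensulfate | N#[N+]c1cc(Br)c(Br)c(Br)c1Oc1cc(Br)cc(Br)c1OC.OS(=O)(=O)[O-] | intermediate
14 | 3,4,5-tribromo-2-(3,5-dibromo-2-methoxyphenoxy)phenol | Oc1cc(Br)c(Br)c(Br)c1Oc1cc(Br)cc(Br)c1OC | intermediate
15 | bis(dibromoboryl) ether of the target (both phenolic oxygens carry BBr2) | BrB(Br)Oc1cc(Br)c(Br)c(Br)c1Oc1cc(Br)cc(Br)c1OB(Br)Br | intermediate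
16 | 3,4,5-tribromo-2-(3,5-dibromo-2-hydroxyphenoxy)phenol | Oc1cc(Br)c(Br)c(Br)c1Oc1cc(Br)cc(Br)c1O | target

**Step count**
Total steps: 8. Longest linear sequence: 8 steps (1 → 2 → 4 → 6 → 9 → 11 → 12 → 14 → 16).

**Steps most likely to fail**

Step 7. The aryl radical (or, if heterolysis intrudes, the aryl cation) at C1 may cyclise onto ring B at C2' or be trapped by the ring-B methoxy oxygen before water is delivered; reduction to the C1–H compound is a second leak. The fallback sets out from 12 and returns at 14. Diazonium salt 13 is made as in step 7 and treated with aqueous KI to give 1,2,3-tribromo-4-(3,5-dibromo-2-methoxyphenoxy)-5-iodobenzene F1; iodine transfer to the aryl radical is faster than ring closure. i-PrMgCl in THF at −40 °C should exchange only the C–I bond, giving [3,4,5-tribromo-2-(3,5-dibromo-2-methoxyphenoxy)phenyl]magnesium chloride F2, which has no halogen ortho to magnesium. Trimethyl borate converts it into dimethyl [3,4,5-tribromo-2-(3,5-dibromo-2-methoxyphenoxy)phenyl]boronate F3, and NaOH/H2O2 at 0 °C oxidises the C–B bond to phenol 14.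

Step 4. Bromination may stall at monobromide 8 because the second site (C3) is flanked by the amino and aryloxy groups, and forcing it may let bromination leak onto ring B. The fallback sets out from 5 (with 7) and returns at 9, brominating before the ether is made. Bromine in acetic acid should convert 5, through 2-bromo-5-fluoro-4-nitroaniline F4, into 2,6-dibromo-3-fluoro-4-nitroaniline F5; the small fluorine does not shield the flanked carbon and ring B is absent. The fluoride of F5 is still the only leaving group ortho to nitro (both bromines are meta), so SNAr with phenol 4 (K2CO3, DMSO, 110 °C) gives 9.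

Step 2. Hydride instead of aryl migration in the Criegee adduct would give the benzoic acid, because the methoxy group is twisted by its two ortho neighbours and the ring carries two bromines. The fallback sets out from 2 and returns at 4, and uses the very acid that the failure delivers:
- Pinnick oxidation (NaClO2, NaH2PO4, 2-methyl-2-butene, t-BuOH/H2O) gives 3,5-dibromo-2-methoxybenzoic acid F6.
- Curtius rearrangement (DPPA, Et3N, t-BuOH, 85 °C) proceeds through 3,5-dibromo-2-methoxybenzoyl azide F7 and 1,5-dibromo-3-isocyanato-2-methoxybenzene F8 to tert-butyl (3,5-dibromo-2-methoxyphenyl)carbamate F9.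
- HCl in dioxane, then base, frees 3,5-dibromo-2-methoxyaniline F10.
- Diazotisation (NaNO2, H2SO4/AcOH, 0 °C) gives 3,5-dibromo-2-methoxybenzenediazonium hydrogensulfate F11, which hot dilute sulfuric acid hydrolyses to phenol 4; no neighbouring aryl ring is present here to intercept the intermediate.

**Further compounds**
F1 | step 7 | 1,2,3-tribromo-4-(3,5-dibromo-2-methoxyphenoxy)-5-iodobenzene | Ic1cc(Br)c(Br)c(Br)c1Oc1cc(Br)cc(Br)c1OC
F2 | step 7 | [3,4,5-tribromo-2-(3,5-dibromo-2-methoxyphenoxy)phenyl]magnesium chloride | Cl[Mg]c1cc(Br)c(Br)c(Br)c1Oc1cc(Br)cc(Br)c1OC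
F3 | step 7 | dimethyl [3,4,5-tribromo-2-(3,5-dibromo-2-methoxyphenoxy)phenyl]boronate | COB(OC)c1cc(Br)c(Br)c(Br)c1Oc1cc(Br)cc(Br)c1OC
F4 | step 4 | 2-bromo-5-fluoro-4-nitroaniline | Nc1cc(F)c([N+](=O)[O-])cc1Br
F5 | step 4 | 2,6-dibromo-3-fluoro-4-nitroaniline | Nc1c(Br)cc([N+](=O)[O-])c(F)c1Br
F6 | step 2 | 3,5-dibromo-2-methoxybenzoic acid | COc1c(Br)cc(Br)cc1C(=O)O
F7 | step 2 | 3,5-dibromo-2-methoxybenzoyl azide | COc1c(Br)cc(Br)cc1C(=O)N=[N+]=[N-]
F8 | step 2 | 1,5-dibromo-3-isocyanato-2-methoxybenzene | COc1c(Br)cc(Br)cc1N=C=O
F9 | step 2 | tert-butyl (3,5-dibromo-2-methoxyphenyl)carbamate | COc1c(Br)cc(Br)cc1NC(=O)OC(C)(C)C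
F10 | step 2 | 3,5-dibromo-2-methoxyaniline | COc1c(Br)cc(Br)cc1N
F11 | step 2 | 3,5-dibromo-2-methoxybenzenediazonium hydrogensulfate | COc1c(Br)cc(Br)cc1[N+]#N.OS(=O)(=O)[O-]
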